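A direct plan would make the C1–C2 bond last: an (S)-propargylic alcohol would be taken in four steps to the silyloxy aldehyde A1, a benzoate ester in four steps to the benzylzinc bromide A2, and A1 with an acetyl halide to the 1-bromoalkyl acetate A3, which a chiral nickel catalyst would couple with A2 to the bis-silyl ether A4 before desilylation. Its weakest steps would be:
(a) the nickel-catalysed enantioconvergent coupling of A3 with A2, an untested benzylzinc case that alone would set C2, on eight-step material, with homocoupling and uncatalysed substitution competing and a C2 epimer that could hardly be removed;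
(b) the silylation, reduction, bromination and zinc insertion that would only turn an ester into a CH2–metal;
(c) the alkylation, hydrogenation and hydrolysis run to A1, four steps and a bought stereocentre spent on an unstable straight-chain aldehyde.

Plan of the new route: seen from C5, C2 and C8 have the same handedness, so the segment C1–C9 with its oxygens on C2 and C8 is C2-symmetric, and C1 and C9 can each be a CH2Cl group. The route cuts aryl–C1 and C9–C10 back to (2R,8R)-1,2:8,9-diepoxynonane, and this to achiral 1,9-dichlorononane-2,8-dione (C1–C2 and C8–C9 from heptanedioyl dichloride and a diazomethane-type carbon at each end). One ketoreductase step sets both stereocentres. The benzene ring is bought; the two oxiranes close together (step 3) and open in turn (steps 5 and 7), the acetate going on in between so that the C8 hydroxyl appears free. No benzylic metal, 1-bromoalkyl ester, silyl ether or late asymmetric coupling remains.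

Key step: step 2

Remark: the SMILES is read as (2R,8S)-8-hydroxy-1-(3-hydroxy-5-methoxyphenyl)tridecan-2-yl acetate, locants C1–C13 below refer to this tridecane chain, the enzyme of step 2 is assumed to come from a commercial panel of Prelog-selective ketoreductases, and in step 1 the silyl group of the diazo reagent is taken to leave as Me3SiCl.

Step 1
Reactants: 1 heptanedioyl dichloride (pimeloyl chloride)
Product: 3 1,9-dichlorononane-2,8-dione, via bis(diazoketone) 2 (not isolated)
Conditions: TMSCHN2 (2 M in hexanes, 2 equiv per acyl chloride), THF/MeCN (1:1), 0 °C → rt; then HCl (4 M in 1,4-dioxane, excess), 0 °C; aq NaHCO3 wash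
Reagents that add atoms: (trimethylsilyl)diazomethane, C[Si](C)(C)C=[N+]=[N-]; hydrogen chloride, Cl
Why: Twofold diazoketone synthesis of the Arndt–Eistert type, in which each acid chloride terminus C-acylates the diazoalkane and chloride takes the silyl group as Me3SiCl, followed by hydrochlorination, in which protonation at the diazo carbon and SN2 displacement of N2 by chloride give each chloromethyl ketone; the excess diazo reagent is destroyed by the HCl.

Step 2
Reactants: 3 1,9-dichlorononane-2,8-dione
Product: 5 (2R,8R)-1,9-dichlorononane-2,8-diol, via hydroxy ketone 4 (not isolated)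
Conditions: Prelog-selective NADH-dependent alcohol dehydrogenase (ketoreductase; e.g. ADH-A of Rhodococcus ruber as lyophilised recombinant cells), NAD+ (1 mol%), 2-propanol (20% v/v), potassium phosphate buffer (50 mM, pH 7.0), 30 °C; EtOAc extraction
Reagents that add atoms: none
Why: Each chloromethyl ketone terminus of 3 should bind with CH2Cl in the small pocket and the chain in the large one, and enzyme-bound NADH, regenerated by the same enzyme from 2-propanol, transfers hydride to the exposed carbonyl face, giving first hydroxy ketone 4 and then diol 5. The closest known reaction type is the alcohol dehydrogenase (ketoreductase) reduction of aliphatic 1-chloroalkan-2-ones to enantiopure chlorohydrins by coupled-substrate transfer hydrogenation. No ring is closed. C2 and C8 are both set by the enzyme in the Prelog sense, oxygen ending where it stands in an (S)-alkan-2-ol, which is R here because CH2Cl outranks the chain; the two carbonyls lie five CH2 apart and are reduced independently, so the C2-symmetric (R,R)-diol should result. The step needs face selection at a dialkyl ketone, which the CH2Cl/long-chain contrast at C1 and C9 secures where the pentyl/chain contrast at C8 of the target could not, and since the wrong enantiomer would need two errors the (S,S)-diol should be negligible and the meso diol the only stereoisomer to purge, by recrystallisation of 5. All of achiral 3 is funnelled into one stereoisomer, with nothing discarded as in a resolution.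

Step 3
Reactants: 5 (2R,8R)-1,9-dichlorononane-2,8-diol
Product: 6 (2R,2'R)-2,2'-(pentane-1,5-diyl)bis(oxirane) [(2R,8R)-1,2:8,9-diepoxynonane]
Conditions: KOH (2.5 equiv), H2O/Et2O, rt; distillation
Reagents that add atoms: none
Why: Twofold intramolecular Williamson reaction (3-exo-tet), each alkoxide displacing its neighbouring primary chloride, so the carbinol carbons are not touched and both stay R.

Step 4
Reactants: 7 3-bromo-5-methoxyphenol
Product: 8 1-(benzyloxy)-3-bromo-5-methoxybenzene
Conditions: BnBr (1.1 equiv), K2CO3 (1.5 equiv), acetone, reflux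
Reagents that add atoms: benzyl bromide, BrCc1ccccc1
Why: Williamson ether synthesis on the phenoxide; benzyl is chosen because it withstands Grignard and cuprate reagents and is removed at the end by hydrogenolysis without touching the acetate.

Step 5
Reactants: 6 (2R,2'R)-2,2'-(pentane-1,5-diyl)bis(oxirane); 8 1-(benzyloxy)-3-bromo-5-methoxybenzene
Product: 10 (2R)-1-[3-(benzyloxy)-5-methoxyphenyl]-7-[(2R)-oxiran-2-yl]heptan-2-ol, via arylmagnesium bromide 9 (not isolated)
Conditions: 8, Mg turnings, I2 (cat.), THF, 45 °C; then slow addition to 6 (3.0 equiv), CuI (10 mol%), THF, −30 °C; sat. aq NH4Cl; excess 6 recovered by distillation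
Reagents that add atoms: none
Why: Copper-catalysed SN2 opening of a terminal oxirane at its CH2 carbon by an aryl Grignard reagent forms the aryl–C1 bond with C2 untouched (R retained), and because the two oxiranes of 6 are homotopic either end gives the same product, so only over-addition has to be held back, which the threefold excess of recoverable 6 and slow addition of 9 should achieve.

Step 6
Reactants: 10 (2R)-1-[3-(benzyloxy)-5-methoxyphenyl]-7-[(2R)-oxiran-2-yl]heptan-2-ol
Product: 11 (2R)-1-[3-(benzyloxy)-5-methoxyphenyl]-7-[(2R)-oxiran-2-yl]heptan-2-yl acetate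
Conditions: Ac2O (1.5 equiv), pyridine (3 equiv), DMAP (5 mol%), CH2Cl2, 0 °C → rt
Reagents that add atoms: acetic anhydride, CC(=O)OC(C)=O
Why: DMAP-catalysed O-acylation of the secondary alcohol occurs at oxygen with retention at C2, and the terminal oxirane is inert to these weakly basic conditions.

Step 7
Reactants: 11 (2R)-1-[3-(benzyloxy)-5-methoxyphenyl]-7-[(2R)-oxiran-2-yl]heptan-2-yl acetate
Product: 12 (2R,8S)-1-[3-(benzyloxy)-5-methoxyphenyl]-8-hydroxytridecan-2-yl acetate
Conditions: n-Bu2CuLi (2.0 equiv; from CuI and n-BuLi, Et2O, −40 °C), Et2O, −40 → −20 °C; quenched at −40 °C with sat. aq NH4Cl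
Reagents that add atoms: n-butyllithium, CCCC[Li]
Why: SN2 opening of the terminal oxirane at C9 by lithium dibutylcuprate (a Gilman reagent) forms the C9–C10 bond without touching C8, so the (R)-oxirane becomes the (8S)-carbinol (the descriptor changes only because pentyl ranks below the chain), while lithium dialkylcuprates do not add to saturated esters at this temperature, so the C2 acetate should survive and the C8 hydroxyl appears unprotected.

Step 8
Reactants: 12 (2R,8S)-1-[3-(benzyloxy)-5-methoxyphenyl]-8-hydroxytridecan-2-yl acetate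
Product: 13 (2R,8S)-8-hydroxy-1-(3-hydroxy-5-methoxyphenyl)tridecan-2-yl acetate
Conditions: H2 (1 atm), 10% Pd/C, EtOAc, rt
Reagents that add atoms: none
Why: Hydrogenolysis of the aryl benzyl ether frees the phenol, and the homobenzylic acetate, the secondary alcohol and both stereocentres are not affected.

**Compound list**

1 | heptanedioyl dichloride (pimeloyl chloride) | ClC(=O)CCCCCC(=O)Cl | starting material
2 | 1,9-bis(diazo)nonane-2,8-dione | [N-]=[N+]=CC(=O)CCCCCC(=O)C=[N+]=[N-] | intermediate (not isolated)
3 | 1,9-dichlorononane-2,8-dione | ClCC(=O)CCCCCC(=O)CCl | intermediate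
4 | (8R)-1,9-dichloro-8-hydroxynonan-2-one | ClCC(=O)CCCCC[C@@H](O)CCl | intermediate (not isolated)
5 | (2R,8R)-1,9-dichlorononane-2,8-diol | ClC[C@H](O)CCCCC[C@@H](O)CCl | intermediate
6 | (2R,2'R)-2,2'-(pentane-1,5-diyl)bis(oxirane) [(2R,8R)-1,2:8,9-diepoxynonane] | C1O[C@@H]1CCCCC[C@@H]1CO1 | intermediate
7 | 3-bromo-5-methoxyphenol | COc1cc(O)cc(Br)c1 | starting material
8 | 1-(benzyloxy)-3-bromo-5-methoxybenzene | COc1cc(Br)cc(OCc2ccccc2)c1 | intermediate
9 | [3-(benzyloxy)-5-methoxyphenyl]magnesium bromide | COc1cc([Mg]Br)cc(OCc2ccccc2)c1 | intermediate (not isolated)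
10 | (2R)-1-[3-(benzyloxy)-5-methoxyphenyl]-7-[(2R)-oxiran-2-yl]heptan-2-ol | C1O[C@@H]1CCCCC[C@H](Cc2cc(OCc3ccccc3)cc(OC)c2)O | intermediate
11 | (2R)-1-[3-(benzyloxy)-5-methoxyphenyl]-7-[(2R)-oxiran-2-yl]heptan-2-yl acetate | C1O[C@@H]1CCCCC[C@H](Cc2cc(OCc3ccccc3)cc(OC)c2)OC(C)=O | intermediate
12 | (2R,8S)-1-[3-(benzyloxy)-5-methoxyphenyl]-8-hydroxytridecan-2-yl acetate | CCCCC[C@H](O)CCCCC[C@H](Cc1cc(OCc2ccccc2)cc(OC)c1)OC(C)=O | intermediate
13 | (2R,8S)-8-hydroxy-1-(3-hydroxy-5-methoxyphenyl)tridecan-2-yl acetate | CCCCC[C@H](O)CCCCC[C@H](Cc1cc(O)cc(OC)c1)OC(C)=O | target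

Total step count: 8. Longest linear sequence: 7 steps (steps 1, 2, 3, 5, 6, 7, 8).

Steps most likely to fail:

Step 2. The reduction of the second carbonyl could be slow or unselective, the alkylating chloroketone could inhibit the enzyme, or the substrate could be too insoluble, any of which would leave hydroxy ketone or meso diol. The fallback sets out from 3 and returns at 6, replacing asymmetric reduction by a kinetic resolution. NaBH4 in MeOH at 0 °C should give 1,9-dichlorononane-2,8-diol F1 (all stereoisomers), and KOH in H2O/Et2O should give 2,2'-(pentane-1,5-diyl)bis(oxirane) F2 (all stereoisomers). A twofold Jacobsen hydrolytic kinetic resolution should then hydrolyse every (S)-oxirane and leave 6. The catalyst would be (R,R)-(salen)Co(OAc), a trivalent cobalt complex with salen = N,N'-bis(3,5-di-tert-butylsalicylidene)cyclohexane-1,2-diaminate, the enantiomer that hydrolyses (S)-alkyloxiranes (2 mol%, H2O 1.15 equiv, THF, 0 °C → rt). By design at most one quarter of F2 can emerge as 6, which would be distilled from the epoxy diol and the tetraol.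

Step 5. Mono-selectivity could be lost through a second arylation of 10 to the diaryl diol or through opening of an oxirane by bromide. The fallback sets out from 8 (through 9) and returns at 10 by a linear sequence without a statistical step. Reagent 9 with (S)-epichlorohydrin and CuI (cat.) in THF at −30 °C should give (2S)-1-[3-(benzyloxy)-5-methoxyphenyl]-3-chloropropan-2-ol F3, and NaOH in aqueous THF (2S)-2-[3-(benzyloxy)-5-methoxybenzyl]oxirane F4. Hex-5-en-1-ylmagnesium bromide F5 (from 6-bromohex-1-ene and Mg) with CuI (cat.) should open F4 to (2R)-1-[3-(benzyloxy)-5-methoxyphenyl]non-8-en-2-ol F6. mCPBA in CH2Cl2 should give (2R)-1-[3-(benzyloxy)-5-methoxyphenyl]-7-(oxiran-2-yl)heptan-2-ol F7 (both oxirane epimers), and a hydrolytic kinetic resolution with the same (R,R)-(salen)Co(OAc) should hydrolyse the (S)-oxirane epimer to a triol and leave 10.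

Step 7. The organometallic reagent could cleave the C2 acetate, the acetyl group could move to the new C8 alkoxide, or the butylcuprate could decay before the oxirane is consumed. The fallback sets out from 6 and returns at 13 by reversing the order of the two openings, so that no ester meets a carbanion. n-BuMgCl (limiting) with CuI (cat.) on excess 6 in THF at −30 °C should give (6S)-1-[(2R)-oxiran-2-yl]undecan-6-ol F8, and NaH, BnBr and Bu4NI in THF (2R)-2-[(6S)-6-(benzyloxy)undecyl]oxirane F9. Reagent 9 with CuI (cat.) should give (2R,8S)-8-(benzyloxy)-1-[3-(benzyloxy)-5-methoxyphenyl]tridecan-2-ol F10, and Ac2O, pyridine and DMAP (2R,8S)-8-(benzyloxy)-1-[3-(benzyloxy)-5-methoxyphenyl]tridecan-2-yl acetate F11. H2 over Pd/C in EtOAc should then remove both benzyl groups to give 13.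

**Further compounds**

F1 | step 2 | 1,9-dichlorononane-2,8-diol (all stereoisomers) | ClCC(O)CCCCCC(O)CCl
F2 | step 2 | 2,2'-(pentane-1,5-diyl)bis(oxirane) (all stereoisomers) | C1OC1CCCCCC1CO1
F3 | step 5 | (2S)-1-[3-(benzyloxy)-5-methoxyphenyl]-3-chloropropan-2-ol | ClC[C@@H](O)Cc1cc(OC)cc(OCc2ccccc2)c1
F4 | step 5 | (2S)-2-[3-(benzyloxy)-5-methoxybenzyl]oxirane | C1O[C@H]1Cc2cc(OC)cc(OCc3ccccc3)c2
F5 | step 5 | hex-5-en-1-ylmagnesium bromide | C=CCCCC[Mg]Br
F6 | step 5 | (2R)-1-[3-(benzyloxy)-5-methoxyphenyl]non-8-en-2-ol | C=CCCCCC[C@@H](O)Cc1cc(OC)cc(OCc2ccccc2)c1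
F7 | step 5 | (2R)-1-[3-(benzyloxy)-5-methoxyphenyl]-7-(oxiran-2-yl)heptan-2-ol (both oxirane epimers) | C1OC1CCCCC[C@@H](O)Cc2cc(OC)cc(OCc3ccccc3)c2
F8 | step 7 | (6S)-1-[(2R)-oxiran-2-yl]undecan-6-ol | CCCCC[C@H](O)CCCCC[C@@H]1CO1
F9 | step 7 | (2R)-2-[(6S)-6-(benzyloxy)undecyl]oxirane | CCCCC[C@H](OCc1ccccc1)CCCCC[C@@H]2CO2
F10 | step 7 | (2R,8S)-8-(benzyloxy)-1-[3-(benzyloxy)-5-methoxyphenyl]tridecan-2-ol | CCCCC[C@H](OCc1ccccc1)CCCCC[C@H](Cc2cc(OCc3ccccc3)cc(OC)c2)O
F11 | step 7 | (2R,8S)-8-(benzyloxy)-1-[3-(benzyloxy)-5-methoxyphenyl]tridecan-2-yl acetate | CCCCC[C@H](OCc1ccccc1)CCCCC[C@H](Cc2cc(OCc3ccccc3)cc(OC)c2)OC(C)=O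
A1 | direct plan | (S)-7-(triisopropylsilyloxy)dodecanal | CCCCC[C@H](O[Si](C(C)C)(C(C)C)C(C)C)CCCCCC=O
A2 | direct plan | 3-methoxy-5-(triisopropylsilyloxy)benzylzinc bromide | COc1cc(C[Zn]Br)cc(O[Si](C(C)C)(C(C)C)C(C)C)c1
A3 | direct plan | (7S)-1-bromo-7-(triisopropylsilyloxy)dodecyl acetate (both C1 epimers) | CCCCC[C@H](O[Si](C(C)C)(C(C)C)C(C)C)CCCCCC(Br)OC(C)=O
A4 | direct plan | (2R,8S)-1-[3-methoxy-5-(triisopropylsilyloxy)phenyl]-8-(triisopropylsilyloxy)tridecan-2-yl acetate | CCCCC[C@H](O[Si](C(C)C)(C(C)C)C(C)C)CCCCC[C@H](Cc1cc(O[Si](C(C)C)(C(C)C)C(C)C)cc(OC)c1)OC(C)=O
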